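## Retrosynthetic overview

1. Atom labels: the seven-membered ring is C2 (carries the secondary methyl)–C3–C4–C5 (ring-fusion carbinol)–C6 (ring-fusion CH)–C10 (ketone)–C11 (quaternary); the five-membered ring is C5–C6–C7–C8 (secondary carbinol)–C9 (gem-dimethyl).
2. Feature used: C2 with its methyl, C3, C4, C5, C10, C11 and C9 with its two methyls map atom for atom onto (R)-pulegone, whose stereocentre is C2. The bicyclo[5.3.0]decanone core differs from it only by C6 inserted into the old C10–C5 ring bond and by the C7–C8 bridge from C6 to C9.
3. Key disconnection: bonds C7–C8 and C5–C6 of a C6=C7 hydroazulenone are made together by a Prins–pinacol ring-enlarging cyclopentene annulation. The substrate is a 1-ethynylcyclohexanol silyl ether (C10) with a dibenzyl acetal (C8) on C9 and a silyloxy group on C5.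
4. That precursor comes from pulegone by copper-catalysed vinyl Grignard addition (C9 quaternary, C8), Rubottom oxidation (C5–O), ozonolysis, acetalisation and ethynylation of C10. After the annulation, C11 is methylated and then alkylated by Michael addition, C6=C7 is hydrogenated, and the butenolide is closed by intramolecular Wittig reaction.
5. Ring order: pulegone six-membered ring (purchased) → cyclopentene and cycloheptenone together (step 8) → butenolide (step 15).

Key step: step 8

Remark: benzyloxytrimethylsilane, ethynylmagnesium bromide, N,O-dimethylhydroxylamine hydrochloride and ketenylidenetriphenylphosphorane are taken as purchased materials; the C11 configuration of compound 20 is of no consequence because C11 becomes planar again in 21 and 22.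

## Route

Step 1
Reactants: 1 (R)-pulegone; 2 vinylmagnesium bromide
Product: 4 trimethylsilyl enol ether of (5R)-5-methyl-2-(2-methylbut-3-en-2-yl)cyclohexanone (C5=C10), via magnesium enolate 3 (not isolated)
Conditions: CuBr·SMe2 (5 mol %), THF, −20 °C; then TMSCl, Et3N, DMPU, −20 °C → rt
Reagents that add atoms: chlorotrimethylsilane, C[Si](C)(C)Cl
Why: Copper-catalysed (Kharasch) 1,4-addition of the vinyl Grignard reagent to the β,β-disubstituted enone builds the quaternary C9 and gives the C5=C10 enolate regiospecifically, which is O-silylated; C2 is untouched and no new stereocentre is formed.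

Step 2
Reactants: 4 trimethylsilyl enol ether
Product: 7 α-hydroxy ketone (C5–OH cis to the C2 methyl), via silyloxy epoxide 5 (not isolated), via silyloxy ketone 6 (not isolated)
Conditions: mCPBA, NaHCO3, CH2Cl2, −20 → 0 °C; then 1 M HCl, THF, rt
Reagents that add atoms: 3-chloroperoxybenzoic acid, OOC(=O)c1cccc(Cl)c1
Why: In this Rubottom oxidation the peracid should epoxidise only the electron-rich tetrasubstituted silyl enol ether (the monosubstituted vinyl group is far less reactive), the silyloxy epoxide opens with 1,4-silyl shift and acid frees the tertiary alcohol; oxygen should enter C5 axially on the half-chair with the C2 methyl equatorial, which leaves the C9 chain and the C2 methyl both equatorial and places C5–O cis to the C2 methyl, any minor epimer being removed by chromatography.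

Step 3
Reactants: 7 α-hydroxy ketone
Product: 8 C5 tert-butyldimethylsilyl ether of 7
Conditions: TBSOTf, 2,6-lutidine, CH2Cl2, 0 °C → rt; dilute aqueous HCl wash
Reagents that add atoms: tert-butyldimethylsilyl triflate, CC(C)(C)[Si](C)(C)OS(=O)(=O)C(F)(F)F
Why: Silyl triflate with 2,6-lutidine is the standard O-silylation for a hindered tertiary alcohol, and the acid wash returns any ketone that was converted into its silyl enol ether.

Step 4
Reactants: 8 silyl ether with vinyl group
Product: 10 keto aldehyde (C8 aldehyde on the quaternary C9), via ozonide 9 (not isolated)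
Conditions: O3, CH2Cl2, −78 °C; then Me2S, −78 °C → rt
Reagents that add atoms: ozone, [O-][O+]=O
Why: Ozonolysis with reductive work-up cleaves the only C=C bond to the neopentyl aldehyde C8, which has no α-hydrogen and can neither enolise nor epimerise.

Step 5
Reactants: 10 keto aldehyde; 11 benzyloxytrimethylsilane (first equivalent)
Product: 12 C8 dibenzyl acetal with free C10 ketone
Conditions: BnOSiMe3 (2.2 equiv in all), TMSOTf (5 mol %), CH2Cl2, −78 → −40 °C; pyridine quench
Reagents that add atoms: benzyloxytrimethylsilane (second equivalent of 11), C[Si](C)(C)OCc1ccccc1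
Why: Noyori acetalisation (two equivalents of the alkoxysilane with catalytic silyl triflate, aprotic, low temperature) transfers both benzyloxy groups to the aldehyde carbon while the two trimethylsilyl groups and the carbonyl oxygen leave as hexamethyldisiloxane, so the dibenzyl acetal forms without protic acid and the tertiary silyl ether stays intact, the C10 ketone next to the fully substituted C5 being too hindered to be ketalised or drawn into a cyclic bis-acetal.

Step 6
Reactants: 12 acetal ketone; 13 ethynylmagnesium bromide
Product: 14 tertiary propargylic alcohol (C10–OH cis to C5–OTBS and ethynyl cis to the C9 chain)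
Conditions: LaCl3·2LiCl (0.3 equiv), THF, 0 °C → rt; aqueous NH4Cl
Reagents that add atoms: none
Why: In this 1,2-addition to the hindered, enolisable ketone (assisted by LaCl3·2LiCl) the ketone chair has the C9 chain and C2 methyl equatorial and the C5–OTBS bond axial, so the small acetylide should enter axially and anti to the C5–O bond (Felkin–Anh polar model with a non-chelating silyl ether), which sets C10 with its oxygen cis to the C5 oxygen.

Step 7
Reactants: 14 propargylic alcohol
Product: 15 bis-silyl ether (C5–OTBS, C10–OTMS) with C10 ethynyl group and C8 dibenzyl acetal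
Conditions: N-(trimethylsilyl)imidazole, CH2Cl2, rt
Reagents that add atoms: N-(trimethylsilyl)imidazole, C[Si](C)(C)n1ccnc1
Why: N-(Trimethylsilyl)imidazole O-silylates hindered tertiary alcohols under neutral conditions, which avoids the silyl triflate and pyridine-base combinations that would ionise the dibenzyl acetal.

Step 8
Reactants: 15 bis-silyl ether acetal
Product: 18 bicyclo[5.3.0]decenone (C6=C7 conjugated with the C10 ketone; C5–OTBS; C8–OBn cis to C5–O), via oxocarbenium ion 16 (not isolated), via cyclohexenyl cation 17 (not isolated)
Conditions: SnCl4 (1.5 equiv), CH2Cl2, −78 → −23 °C; Et3N/MeOH, then aqueous NaHCO3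
Reagents that add atoms: none
Why: SnCl4 removes one benzyloxy group to give the E-configured benzyl oxocarbenium ion at C8, the terminal alkyne carbon C7 attacks it (Prins step), and the developing cyclohexenyl cation at C6 is quenched by 1,2-shift of the C10–C5 bond while the C10 silyloxy group becomes the ketone with loss of the trimethylsilyl group (pinacol step); this is the known Prins–pinacol ring-enlarging cyclopentene annulation of 1-alkynylcycloalkanol acetals. The transient six-membered ring (C8, C9, C5, C10, C6, C7) closes 6-endo-dig with respect to the alkyne with the oxocarbenium C=O bond exocyclic, and the shift of C5 from C10 to C6 then contracts it to the cyclopentene (C5, C6, C7, C8, C9) and in the same event enlarges the pulegone ring to the cycloheptenone by inserting C6 between C10 and C5. The only new stereocentre, C8, is set in the chair-like cyclisation array, which is cis-fused to the cyclohexane chair with the C5–C4 bond axial and the C5–O bond equatorial on the forming ring, so the benzyloxy group of the E-oxocarbenium ion takes the equatorial position away from the axial C4 methylene and C8–O ends up cis to C5–O. C5 migrates with retention, so C5 and the pulegone centre C2 are carried through unchanged. The step needs migration of C5 and not of C11, which is secured because the empty orbital of the cyclohexenyl cation lies in the plane of the new ring and overlaps only with the ring bond C10–C5; it also needs the alkyne to outrun capture of the oxocarbenium ion by the C10 oxygen, which the gem-dimethyl group at C9 and the silyl cap on that oxygen favour.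

Step 9
Reactants: 18 bicyclic enone
Product: 20 C11-methyl enone, via lithium enolate 19 (not isolated)
Conditions: LiN(iPr)2, THF, −78 °C; MeI, DMPU, −78 → −30 °C
Reagents that add atoms: iodomethane, CI
Why: Kinetic deprotonation can occur only at C11 because C6 is sp2, and the cross-conjugated lithium enolate is C-methylated (enolate alkylation), expected anti to the C2 methyl, the C11 configuration being erased in the next step.

Step 10
Reactants: 20 C11-methyl enone
Product: 22 trimethylsilyl dienol ether (C11=C10–OTMS), via lithium enolate 21 (not isolated)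
Conditions: LiN(iPr)2, THF, −78 → −40 °C; TMSCl, Et3N, −78 → 0 °C; pentane, filtration
Reagents that add atoms: chlorotrimethylsilane, C[Si](C)(C)Cl
Why: A second kinetic α'-deprotonation gives the tetrasubstituted cross-conjugated enolate, which is O-silylated, so that the following Michael addition can be run under Lewis acid and avoids the proton transfer and oligomerisation typical of a lithium enolate with a vinyl ketone.

Step 11
Reactants: 23 benzyloxyacetyl chloride; 24 N,O-dimethylhydroxylamine hydrochloride
Product: 25 2-(benzyloxy)-N-methoxy-N-methylacetamide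
Conditions: pyridine, CH2Cl2, 0 °C → rt
Reagents that add atoms: none
Why: N-Acylation of the hydroxylamine by the acid chloride (Weinreb amide formation) is fast and clean.

Step 12
Reactants: 25 Weinreb amide; 2 vinylmagnesium bromide
Product: 27 1-(benzyloxy)but-3-en-2-one, via magnesium chelate 26 (not isolated)
Conditions: THF, −78 → 0 °C; poured into cold 1 M HCl
Reagents that add atoms: none
Why: In this Weinreb ketone synthesis the five-membered magnesium chelate persists until work-up so that only one vinyl group adds, and the inverse acidic quench keeps the liberated amine from adding to the vinyl ketone.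

Step 13
Reactants: 22 silyl dienol ether; 27 1-(benzyloxy)but-3-en-2-one
Product: 29 Michael adduct with quaternary C11 (C11 methyl cis to C2 methyl; 4-benzyloxy-3-oxobutyl chain trans), via adduct silyl enol ether 28 (not isolated)
Conditions: BF3·OEt2 (0.2 equiv), iPrOH (1.1 equiv), CH2Cl2, −78 °C
Reagents that add atoms: none
Why: In this Mukaiyama–Michael addition the activated vinyl ketone should be attacked by C11 from the face opposite the C2 methyl (held pseudoaxial by A(1,2) strain with the C11 methyl, as in alkylations of 2,3-dimethylcyclohexanone enolates), which sets the quaternary C11, and the alcohol takes up the silyl group of the adduct; the fixed s-trans geometry of the C11=C10–C6=C7 diene rules out a competing cycloaddition.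

Step 14
Reactants: 29 Michael adduct
Product: 30 trans-fused keto diol (C6–H trans to C5–OTBS; free C8–OH; side chain CH2CH2C(=O)CH2OH)
Conditions: H2 (1–3 atm), Pd(OH)2/C, EtOAc, rt
Reagents that add atoms: none
Why: Heterogeneous catalytic hydrogenation saturates the conjugated C6=C7 bond and hydrogenolyses both benzyl ethers, and hydrogen should add to the face of the cyclopentene opposite the C5 silyloxy and C8 benzyloxy groups, which gives C6–H trans to C5–O.

Step 15
Reactants: 30 keto diol; 31 ketenylidenetriphenylphosphorane
Product: 33 butenolide with C5–OTBS, via ester ylide 32 (not isolated)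
Conditions: toluene, 80 °C
Reagents that add atoms: none
Why: In this Bestmann butenolide synthesis the primary α-ketol hydroxyl adds to the ketene to give a phosphoranylidene acetate that closes by intramolecular Wittig olefination onto the adjacent ketone, while the neopentyl secondary C8 hydroxyl should acylate far more slowly and the neutral conditions spare the epimerisable C6 and the β-silyloxy ketone.

Step 16
Reactants: 33 silyl-protected butenolide
Product: 34 target compound CNP0077405.1
Conditions: HF (48 % aqueous), MeCN, 0 °C → rt
Reagents that add atoms: none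
Why: Acidic fluoride desilylation removes the tertiary silyl ether without the basic conditions that would cause retro-aldol cleavage of the C5–C6 bond or deprotonate the butenolide.

## Compound list

1 | (R)-pulegone, (5R)-5-methyl-2-(propan-2-ylidene)cyclohexan-1-one | C[C@@H]1CCC(=C(C)C)C(=O)C1 | starting material
2 | vinylmagnesium bromide | C=C[Mg]Br | starting material
3 | bromomagnesium C5=C10 enolate of (5R)-5-methyl-2-(2-methylbut-3-en-2-yl)cyclohexanone | C[C@@H]1CCC(C(C)(C)C=C)=C(O[Mg]Br)C1 | intermediate
4 | trimethylsilyl enol ether of (5R)-5-methyl-2-(2-methylbut-3-en-2-yl)cyclohexanone | C[C@@H]1CCC(C(C)(C)C=C)=C(O[Si](C)(C)C)C1 | intermediate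
5 | C5,C10 silyloxy epoxide of 4 (epoxide oxygen cis to the C2 methyl) | C[C@@H]1CC[C@]2(C(C)(C)C=C)O[C@]2(O[Si](C)(C)C)C1 | intermediate
6 | 2-(trimethylsilyloxy) ketone (C5–OTMS cis to the C2 methyl) | C[C@@H]1CC[C@@](O[Si](C)(C)C)(C(C)(C)C=C)C(=O)C1 | intermediate
7 | 2-hydroxy-5-methyl-2-(2-methylbut-3-en-2-yl)cyclohexan-1-one, C5–OH cis to the C2 methyl, C9 chain trans | C[C@@H]1CC[C@@](O)(C(C)(C)C=C)C(=O)C1 | intermediate
8 | C5 tert-butyldimethylsilyl ether of 7 | C[C@@H]1CC[C@@](O[Si](C)(C)C(C)(C)C)(C(C)(C)C=C)C(=O)C1 | intermediate
9 | ozonide (1,2,4-trioxolane) of 8, mixture at the trioxolane carbon | C[C@@H]1CC[C@@](O[Si](C)(C)C(C)(C)C)(C(C)(C)C2OCOO2)C(=O)C1 | intermediate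
10 | 2-[1-(tert-butyldimethylsilyloxy)-4-methyl-2-oxocyclohexyl]-2-methylpropanal (C5–O cis to the C2 methyl) | C[C@@H]1CC[C@@](O[Si](C)(C)C(C)(C)C)(C(C)(C)C=O)C(=O)C1 | intermediate
11 | benzyloxytrimethylsilane | C[Si](C)(C)OCc1ccccc1 | starting material
12 | dibenzyl acetal of 10 (C8 acetal, free C10 ketone) | C[C@@H]1CC[C@@](O[Si](C)(C)C(C)(C)C)(C(C)(C)C(OCc2ccccc2)OCc2ccccc2)C(=O)C1 | intermediate
13 | ethynylmagnesium bromide | C#C[Mg]Br | starting material
14 | 1-ethynylcyclohexanol from 12 (C10–OH cis to C5–OTBS, ethynyl cis to the C9 chain) | C[C@@H]1CC[C@@](O[Si](C)(C)C(C)(C)C)(C(C)(C)C(OCc2ccccc2)OCc2ccccc2)[C@@](O)(C#C)C1 | intermediate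
15 | C10 trimethylsilyl ether of 14 (annulation precursor) | C[C@@H]1CC[C@@](O[Si](C)(C)C(C)(C)C)(C(C)(C)C(OCc2ccccc2)OCc2ccccc2)[C@@](O[Si](C)(C)C)(C#C)C1 | intermediate
16 | benzyl oxocarbenium ion at C8 derived from 15 | C[C@@H]1CC[C@@](O[Si](C)(C)C(C)(C)C)(C(C)(C)C=[O+]Cc2ccccc2)[C@@](O[Si](C)(C)C)(C#C)C1 | intermediate
17 | cis-fused bicyclic cyclohexenyl cation (cation at C6, C7–C8 bond formed, C8–OBn cis to C5–OTBS) | C[C@@H]1CC[C@@]2(O[Si](C)(C)C(C)(C)C)C(C)(C)[C@H](OCc3ccccc3)C=[C+][C@@]2(O[Si](C)(C)C)C1 | intermediate
18 | bicyclo[5.3.0]decenone: C6=C7 enone, C10 ketone, C5–OTBS, C8–OBn cis to C5–O, C2 methyl cis to C5–O | C[C@@H]1CC[C@]2(O[Si](C)(C)C(C)(C)C)C(=C[C@@H](OCc3ccccc3)C2(C)C)C(=O)C1 | intermediate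
19 | cross-conjugated lithium enolate of 18 (C10=C11) | C[C@@H]1CC[C@]2(O[Si](C)(C)C(C)(C)C)C(=C[C@@H](OCc3ccccc3)C2(C)C)C(O[Li])=C1 | intermediate
20 | C11-methyl derivative of 18 (C11 methyl trans to C2 methyl expected; either epimer serves) | C[C@@H]1CC[C@]2(O[Si](C)(C)C(C)(C)C)C(=C[C@@H](OCc3ccccc3)C2(C)C)C(=O)[C@H]1C | intermediate
21 | tetrasubstituted lithium enolate of 20 (C10=C11) | C[C@@H]1CC[C@]2(O[Si](C)(C)C(C)(C)C)C(=C[C@@H](OCc3ccccc3)C2(C)C)C(O[Li])=C1C | intermediate
22 | trimethylsilyl dienol ether of 20 (C11=C10–OTMS, C6=C7) | C[C@@H]1CC[C@]2(O[Si](C)(C)C(C)(C)C)C(=C[C@@H](OCc3ccccc3)C2(C)C)C(O[Si](C)(C)C)=C1C | intermediate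
23 | benzyloxyacetyl chloride | ClC(=O)COCc1ccccc1 | starting material
24 | N,O-dimethylhydroxylamine hydrochloride | CNOC.Cl | starting material
25 | 2-(benzyloxy)-N-methoxy-N-methylacetamide | CON(C)C(=O)COCc1ccccc1 | intermediate
26 | bromomagnesium chelate of the tetrahedral vinyl adduct of 25 | C=CC(O[Mg]Br)(COCc1ccccc1)N(C)OC | intermediate
27 | 1-(benzyloxy)but-3-en-2-one | C=CC(=O)COCc1ccccc1 | intermediate
28 | silyl enol ether of the Michael adduct (side-chain enol ether) | C[C@@H]1CC[C@]2(O[Si](C)(C)C(C)(C)C)C(=C[C@@H](OCc3ccccc3)C2(C)C)C(=O)[C@@]1(C)CC=C(O[Si](C)(C)C)COCc1ccccc1 | intermediate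
29 | Michael adduct: 18 carrying at C11 a methyl (cis to C2 methyl) and a 4-(benzyloxy)-3-oxobutyl chain (trans) | C[C@@H]1CC[C@]2(O[Si](C)(C)C(C)(C)C)C(=C[C@@H](OCc3ccccc3)C2(C)C)C(=O)[C@@]1(C)CCC(=O)COCc1ccccc1 | intermediate
30 | trans-fused keto diol: C6–H trans to C5–OTBS, free C8–OH, 4-hydroxy-3-oxobutyl chain at C11 | C[C@@H]1CC[C@]2(O[Si](C)(C)C(C)(C)C)[C@H](C[C@@H](O)C2(C)C)C(=O)[C@@]1(C)CCC(=O)CO | intermediate
31 | ketenylidenetriphenylphosphorane | O=C=C=P(c1ccccc1)(c1ccccc1)c1ccccc1 | starting material
32 | (triphenylphosphoranylidene)acetate ester of the primary hydroxyl of 30 | C[C@@H]1CC[C@]2(O[Si](C)(C)C(C)(C)C)[C@H](C[C@@H](O)C2(C)C)C(=O)[C@@]1(C)CCC(=O)COC(=O)C=P(c1ccccc1)(c1ccccc1)c1ccccc1 | intermediate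
33 | C5 tert-butyldimethylsilyl ether of the target (butenolide in place) | C[C@@H]1CC[C@]2(O[Si](C)(C)C(C)(C)C)[C@H](C[C@@H](O)C2(C)C)C(=O)[C@@]1(C)CCC1=CC(=O)OC1 | intermediate
34 | CNP0077405.1 | C[C@@H]1CC[C@]2(O)[C@H](C[C@@H](O)C2(C)C)C(=O)[C@@]1(C)CCC1=CC(=O)OC1 | target

## Step count and risks

Total step count: 16. Longest linear sequence: 14 steps from (R)-pulegone (steps 1–10 and 13–16); steps 11 and 12 make the Michael acceptor.

Steps most likely to fail:

1. Step 8. The unactivated terminal alkyne may add too slowly to the C8 oxocarbenium ion, so that the C10 silyloxy oxygen captures the ion (closure to a bicyclic tetrahydrofuranyl acetal with loss of the silyl group), or chloride intercepts the strained vinyl cation before C5 shifts. The fallback sets out from ketone 12 and returns at enone 18. Vinylmagnesium bromide 2 (LaCl3·2LiCl, THF) should add to C10 as the acetylide does, giving the vinyl carbinol F1, and N-(trimethylsilyl)imidazole then gives the trimethylsilyl ether F2. SnCl4 (CH2Cl2, −78 → −23 °C) then effects the alkene form of the annulation (Prins–pinacol ring-enlarging cyclopentane annulation, with a better π-nucleophile and an ordinary secondary cation at C6) to give the saturated bicyclic ketone F3. Equilibrating enol silylation toward the ring-fusion carbon (Me3SiI, (Me3Si)2NH, CH2Cl2) gives the C10=C6 silyl enol ether F4. Saegusa–Ito dehydrogenation (Pd(OAc)2, MeCN), in which β-hydride loss is possible only from C7, returns 18.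

2. Step 13. The vinyl ketone may oligomerise under the Lewis acid and the hindered tetrasubstituted silyl enol ether may be protodesilylated back to the ketone before the C–C bond forms, with erosion of facial selectivity at C11 if forcing conditions are needed. The fallback sets out from methyl ketone 20 (through its lithium enolate 21) and returns at 29. Weinreb amide 25 is treated with [1-(trimethylsilyl)vinyl]magnesium bromide (THF, 0 °C) to give the α-silyl vinyl ketone F5. Lithium enolate 21 (LiN(iPr)2, THF, −78 °C) is added to F5 in a Stork–Ganem Michael addition, in which the silyl group stabilises the adduct enolate and suppresses oligomerisation, giving the α-silyl diketone F6. Mild methanolysis (catalytic K2CO3, MeOH, 0 °C) removes the C-silyl group to give 29.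

3. Step 14. Hydrogen may be delivered to the face of C6=C7 that carries the C5 and C8 oxygens (cis ring fusion), and the allylic C8–O bond may be hydrogenolysed before the alkene is saturated. The fallback sets out from 29 and returns at 30. Conjugate reduction with [(Ph3P)CuH]6 (toluene, rt) followed by protonation of the copper enolate at C6 from the open face opposite the C5 silyloxy group on work-up should give the saturated bis-benzyl ether F7 without touching the C8–O bond. Hydrogenolysis of the now non-allylic benzyl ethers (H2, Pd(OH)2/C, EtOAc) then gives 30.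

Further compounds
F1 | step 8 | vinyl carbinol, analogue of 14 with vinyl in place of ethynyl at C10 | C[C@@H]1CC[C@@](O[Si](C)(C)C(C)(C)C)(C(C)(C)C(OCc2ccccc2)OCc2ccccc2)[C@@](O)(C=C)C1
F2 | step 8 | C10 trimethylsilyl ether of F1 | C[C@@H]1CC[C@@](O[Si](C)(C)C(C)(C)C)(C(C)(C)C(OCc2ccccc2)OCc2ccccc2)[C@@](O[Si](C)(C)C)(C=C)C1
F3 | step 8 | saturated bicyclo[5.3.0]decan-10-one, 6,7-dihydro analogue of 18 (C6 configuration left open, erased later) | C[C@@H]1CC[C@]2(O[Si](C)(C)C(C)(C)C)C(C[C@@H](OCc3ccccc3)C2(C)C)C(=O)C1
F4 | step 8 | C10=C6 trimethylsilyl enol ether of F3 | C[C@@H]1CC[C@]2(O[Si](C)(C)C(C)(C)C)C(C[C@@H](OCc3ccccc3)C2(C)C)=C(O[Si](C)(C)C)C1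
F5 | step 13 | 1-(benzyloxy)-3-(trimethylsilyl)but-3-en-2-one | C=C([Si](C)(C)C)C(=O)COCc1ccccc1
F6 | step 13 | α-silyl Michael adduct, 29 with a trimethylsilyl group on the side-chain carbon next to the ketone (mixture at that carbon) | C[C@@H]1CC[C@]2(O[Si](C)(C)C(C)(C)C)C(=C[C@@H](OCc3ccccc3)C2(C)C)C(=O)[C@@]1(C)CC([Si](C)(C)C)C(=O)COCc1ccccc1
F7 | step 14 | 6,7-dihydro derivative of 29 with both benzyl ethers kept (C6–H trans to C5–O) | C[C@@H]1CC[C@]2(O[Si](C)(C)C(C)(C)C)[C@H](C[C@@H](OCc3ccccc3)C2(C)C)C(=O)[C@@]1(C)CCC(=O)COCc1ccccc1
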